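**Retrosynthetic overview**
Ring A is a hexasubstituted benzene. Its edge C6 (arylethyl), C1 (CO2Me), C2 (OH), C3 (prenyl) repeats the C6–C5–C4–C3 edge of a 4-oxygenated 2-pyrone-5-carboxylate, and C4 (OH)/C5 (prenyl) are the two carbons of an oxygen-polarised alkyne.
Key disconnection: ring A bonds C3–C4 and C5–C6, made by an inverse-demand [4+2] of an acetoxypyrone ester with a silyl ynol ether, the lactone bridge leaving as CO2.
The pyrone comes from enol lactonisation of a C-acylated dimethyl 3-oxoglutarate. Its C3 prenyl group is placed on the oxoglutarate before acylation, so no ambident hydroxypyrone has to be alkylated.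
The ynol ether comes from a Kowalski ynolate rearrangement of methyl 4-methylpent-3-enoate followed by O-silylation.
Ring order: ring B is bought, the pyrone ring is closed next, and ring A is formed last from it. Deacetylation and desilylation finish the route.

Key step: step 9

Remark: the target has no stereocentre and no alkene capable of E/Z isomerism, so no configuration has to be set. The stereocentres that appear in the open-chain keto esters and in the bridged cycloadduct are labile or are destroyed, so these compounds are drawn without configuration.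

**Route**

Step 1
Reactants: 1 3-(4-hydroxyphenyl)propanoic acid
Product: 2 tert-butyldimethylsilyl 3-[4-(tert-butyldimethylsilyloxy)phenyl]propanoate
Conditions: t-BuMe2SiCl (2.5 equiv), imidazole (5 equiv), DMF, rt; cold water/pentane work-up
Reagents that add atoms: tert-butyldimethylsilyl chloride, CC(C)(C)[Si](C)(C)Cl
Why: Imidazole-mediated silylation converts the phenol into its silyl ether and the acid into its silyl ester in one operation, and the silyl ester is wanted because it is the direct substrate of step 2.

Step 2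
Reactants: 2 tert-butyldimethylsilyl 3-[4-(tert-butyldimethylsilyloxy)phenyl]propanoate
Product: 3 3-[4-(tert-butyldimethylsilyloxy)phenyl]propanoyl chloride
Conditions: (COCl)2 (1.2 equiv), DMF (cat.), CH2Cl2, 0 °C → rt; concentrate and use crude
Reagents that add atoms: oxalyl chloride, O=C(Cl)C(=O)Cl
Why: The Vilsmeier reagent formed from (COCl)2 and catalytic DMF converts a tert-butyldimethylsilyl ester into the acid chloride with release of the silyl chloride instead of HCl, so this acyl chloride formation runs under neutral conditions that the aryl silyl ether tolerates.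

Step 3
Reactants: 4 dimethyl 3-oxopentanedioate (dimethyl 1,3-acetonedicarboxylate), 5 1-bromo-3-methylbut-2-ene (prenyl bromide)
Product: 6 dimethyl 2-(3-methylbut-2-enyl)-3-oxopentanedioate
Conditions: 4 (2.0 equiv), NaH (1.0 equiv), THF, 0 °C; then 5 (1.0 equiv), 0 °C → rt
Reagents that add atoms: none
Why: SN2 C-alkylation of the soft sodium enolate of a β-keto diester by a primary allylic bromide (acetoacetic ester type alkylation) is reliable, the excess of cheap 4 holds back dialkylation, the new α-stereocentre is racemic, labile and disappears in step 5, and placing the future C3 prenyl group here avoids the O- versus C-alkylation problem of an ambident 4-hydroxypyrone.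

Step 4
Reactants: 3 3-[4-(tert-butyldimethylsilyloxy)phenyl]propanoyl chloride, 6 dimethyl 2-(3-methylbut-2-enyl)-3-oxopentanedioate
Product: 7 dimethyl 2-{3-[4-(tert-butyldimethylsilyloxy)phenyl]propanoyl}-4-(3-methylbut-2-enyl)-3-oxopentanedioate
Conditions: MgCl2 (1.1 equiv), pyridine (2.2 equiv), CH2Cl2, 0 °C → rt; cold aqueous citric acid
Reagents that add atoms: none
Why: In this soft-enolisation C-acylation of a β-keto ester with MgCl2 and an amine base, the magnesium-chelated enolate forms at the unsubstituted and more acidic C4 methylene of 6, chelation directs the acid chloride to carbon, only this site gives a product held as a stable enolised tricarbonyl chelate, and the stereocentres are labile and of no consequence.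

Step 5
Reactants: 7 dimethyl 2-{3-[4-(tert-butyldimethylsilyloxy)phenyl]propanoyl}-4-(3-methylbut-2-enyl)-3-oxopentanedioate
Product: 8 methyl 6-{2-[4-(tert-butyldimethylsilyloxy)phenyl]ethyl}-4-hydroxy-3-(3-methylbut-2-enyl)-2-oxo-2H-pyran-5-carboxylate
Conditions: DBU (1.1 equiv), 4 Å MS, toluene, 80 °C; cold aqueous citric acid
Reagents that add atoms: none
Why: In this enol lactonisation (the standard closure of 3,5-dioxo esters to 4-hydroxy-2-pyrones) the oxygen of the enolised side-chain ketone attacks the remote ester in a 6-exo-trig acyl substitution, loss of methanol and enolisation give the acidic pyronate as thermodynamic sink, and because substrate and product buffer the DBU the aryl silyl ether and the prenyl group are not at risk.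

Step 6
Reactants: 8 methyl 6-{2-[4-(tert-butyldimethylsilyloxy)phenyl]ethyl}-4-hydroxy-3-(3-methylbut-2-enyl)-2-oxo-2H-pyran-5-carboxylate
Product: 9 methyl 4-acetoxy-6-{2-[4-(tert-butyldimethylsilyloxy)phenyl]ethyl}-3-(3-methylbut-2-enyl)-2-oxo-2H-pyran-5-carboxylate
Conditions: Ac2O (1.5 equiv), Et3N (1.5 equiv), DMAP (cat.), CH2Cl2, 0 °C
Reagents that add atoms: acetic anhydride, CC(=O)OC(C)=O
Why: O-acylation of the acidic C4 hydroxyl under nucleophilic catalysis is fast, and the O-to-C3 acyl migration that normally troubles 4-acyloxypyrones under DMAP is blocked by the C3 prenyl group.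

Step 7
Reactants: 10 4-methylpent-3-enoic acid
Product: 11 methyl 4-methylpent-3-enoate
Conditions: MeI (1.5 equiv), K2CO3 (1.5 equiv), DMF, rt
Reagents that add atoms: iodomethane, CI
Why: Carboxylate SN2 alkylation gives the ester without acid, which would close this β,γ-unsaturated acid to the γ,γ-dimethylbutyrolactone, and K2CO3 at room temperature is too weak a base to move the alkene into conjugation.

Step 8
Reactants: 11 methyl 4-methylpent-3-enoate
Product: 14 triisopropyl(5-methylhex-4-en-1-ynyloxy)silane, via lithium dibromoenolate 12 (not isolated), via lithium ynolate 13 (not isolated)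
Conditions: CH2Br2, lithium 2,2,6,6-tetramethylpiperidide, THF, −78 °C; 11; LiN(SiMe3)2; n-BuLi, −78 °C → rt; i-Pr3SiOTf, −78 → 0 °C; Et3N-deactivated silica
Reagents that add atoms: dibromomethane, BrCBr; triisopropylsilyl trifluoromethanesulfonate, CC(C)[Si](OS(=O)(=O)C(F)(F)F)(C(C)C)C(C)C
Why: This is a Kowalski ester homologation halted at the ynolate, in which LiCHBr2 adds to the ester, the derived dibromoketone is deprotonated to 12, bromine–lithium exchange triggers the 1,2-shift of the prenyl CH2 group with loss of LiBr to give 13, and the bulky silyl triflate silylates the ynolate on oxygen rather than on carbon.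

Step 9
Reactants: 9 methyl 4-acetoxy-6-{2-[4-(tert-butyldimethylsilyloxy)phenyl]ethyl}-3-(3-methylbut-2-enyl)-2-oxo-2H-pyran-5-carboxylate, 14 triisopropyl(5-methylhex-4-en-1-ynyloxy)silane
Product: 16 methyl 2-acetoxy-6-{2-[4-(tert-butyldimethylsilyloxy)phenyl]ethyl}-3,5-bis(3-methylbut-2-enyl)-4-(triisopropylsilyloxy)benzoate, via bridged lactone 15 (not isolated)
Conditions: 14 (2.5 equiv, in portions), AgNTf2 (10 mol %), 4 Å MS, ClCH2CH2Cl, 25 → 70 °C
Reagents that add atoms: none
Why: The alkyne carbon that carries the prenyl group is the nucleophilic end of 14 and bonds to pyrone C6, the position activated vinylogously by both the C5 ester and the lactone carbonyl, while the emerging silyl ketenium carbon is captured by C3 of the resulting dienolate, so the inverse-demand [4+2] is highly asynchronous and forms ring A bonds C5–C6 and C3–C4. The closest known reaction type is the Diels–Alder/retro-Diels–Alder benzannulation of 2-pyrone carboxylates with ynamines, alkynyl ethers and, under AgNTf2 promotion, siloxyalkynes. Ring A is closed intermolecularly as the carbocyclic six-membered ring of the 2-oxabicyclo[2.2.2]octa-5,7-dien-3-one 15, whose lactone bridge then leaves as CO2 in a retro-[4+2] driven by aromatisation. The two bridgehead stereocentres of racemic 15 are erased in that loss, so no stereocontrol is required. The step needs regioselectivity, which the matched polarisation of the partners secures (the reverse orientation would join the oxygen-bearing alkyne carbon to the electrophilic C6), and periselectivity over [2+2] closure at C5, which is favoured by the irreversible loss of CO2 from the [4+2] adduct and by the crowding at C5. The O-acetyl group tempers donation from the C4 oxygen so that the diene stays electron-poor, and the trisubstituted alkenes are far too weakly nucleophilic to compete with the ynol ether.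

Step 10
Reactants: 16 methyl 2-acetoxy-6-{2-[4-(tert-butyldimethylsilyloxy)phenyl]ethyl}-3,5-bis(3-methylbut-2-enyl)-4-(triisopropylsilyloxy)benzoate
Product: 17 methyl 6-{2-[4-(tert-butyldimethylsilyloxy)phenyl]ethyl}-2-hydroxy-3,5-bis(3-methylbut-2-enyl)-4-(triisopropylsilyloxy)benzoate
Conditions: K2CO3 (0.3 equiv), MeOH/THF, 0 °C, short time; aqueous NH4Cl
Reagents that add atoms: none
Why: Base-catalysed transesterification removes the aryl acetate, by far the best acyl donor present, while exchange at the methyl ester is degenerate in methanol and the short cold exposure should leave both aryl silyl ethers in place (their premature loss would be harmless, since step 11 removes them).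

Step 11
Reactants: 17 methyl 6-{2-[4-(tert-butyldimethylsilyloxy)phenyl]ethyl}-2-hydroxy-3,5-bis(3-methylbut-2-enyl)-4-(triisopropylsilyloxy)benzoate
Product: 18 methyl 2,4-dihydroxy-6-[2-(4-hydroxyphenyl)ethyl]-3,5-bis(3-methylbut-2-enyl)benzoate (CNP0133671.0)
Conditions: Bu4NF (2.5 equiv), AcOH (2.5 equiv), THF, 0 °C → rt
Reagents that add atoms: none
Why: Fluoride-induced desilylation of both aryl silyl ethers is driven by the Si–F bond and the good phenoxide leaving groups, and the acetic acid buffer keeps the medium close to neutral so that the methyl ester is not attacked and the ortho-prenylphenols are not cyclised to chromans.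

**Compound list**
1 | 3-(4-hydroxyphenyl)propanoic acid | OC(=O)CCc1ccc(O)cc1 | starting material
2 | tert-butyldimethylsilyl 3-[4-(tert-butyldimethylsilyloxy)phenyl]propanoate | CC(C)(C)[Si](C)(C)OC(=O)CCc1ccc(O[Si](C)(C)C(C)(C)C)cc1 | intermediate
3 | 3-[4-(tert-butyldimethylsilyloxy)phenyl]propanoyl chloride | O=C(Cl)CCc1ccc(O[Si](C)(C)C(C)(C)C)cc1 | intermediate
4 | dimethyl 3-oxopentanedioate | COC(=O)CC(=O)CC(=O)OC | starting material
5 | 1-bromo-3-methylbut-2-ene | CC(C)=CCBr | starting material
6 | dimethyl 2-(3-methylbut-2-enyl)-3-oxopentanedioate | COC(=O)CC(=O)C(CC=C(C)C)C(=O)OC | intermediate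
7 | dimethyl 2-{3-[4-(tert-butyldimethylsilyloxy)phenyl]propanoyl}-4-(3-methylbut-2-enyl)-3-oxopentanedioate | COC(=O)C(CC=C(C)C)C(=O)C(C(=O)OC)C(=O)CCc1ccc(O[Si](C)(C)C(C)(C)C)cc1 | intermediate
8 | methyl 6-{2-[4-(tert-butyldimethylsilyloxy)phenyl]ethyl}-4-hydroxy-3-(3-methylbut-2-enyl)-2-oxo-2H-pyran-5-carboxylate | O=C1OC(CCc2ccc(O[Si](C)(C)C(C)(C)C)cc2)=C(C(=O)OC)C(O)=C1CC=C(C)C | intermediate
9 | methyl 4-acetoxy-6-{2-[4-(tert-butyldimethylsilyloxy)phenyl]ethyl}-3-(3-methylbut-2-enyl)-2-oxo-2H-pyran-5-carboxylate | O=C1OC(CCc2ccc(O[Si](C)(C)C(C)(C)C)cc2)=C(C(=O)OC)C(OC(C)=O)=C1CC=C(C)C | intermediate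
10 | 4-methylpent-3-enoic acid | CC(C)=CCC(=O)O | starting material
11 | methyl 4-methylpent-3-enoate | COC(=O)CC=C(C)C | intermediate
12 | lithium 1,1-dibromo-5-methylhexa-1,4-dien-2-olate (not isolated) | [Li+].[O-]C(CC=C(C)C)=C(Br)Br | intermediate
13 | lithium 5-methylhex-4-en-1-yn-1-olate (not isolated) | [Li+].[O-]C#CCC=C(C)C | intermediate
14 | triisopropyl(5-methylhex-4-en-1-ynyloxy)silane | CC(C)=CCC#CO[Si](C(C)C)(C(C)C)C(C)C | intermediate
15 | methyl 5-acetoxy-1-{2-[4-(tert-butyldimethylsilyloxy)phenyl]ethyl}-4,7-bis(3-methylbut-2-enyl)-3-oxo-8-(triisopropylsilyloxy)-2-oxabicyclo[2.2.2]octa-5,7-diene-6-carboxylate (racemic, not isolated) | O=C1OC2(CCc3ccc(O[Si](C)(C)C(C)(C)C)cc3)C(C(=O)OC)=C(OC(C)=O)C1(CC=C(C)C)C(O[Si](C(C)C)(C(C)C)C(C)C)=C2CC=C(C)C | intermediate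
16 | methyl 2-acetoxy-6-{2-[4-(tert-butyldimethylsilyloxy)phenyl]ethyl}-3,5-bis(3-methylbut-2-enyl)-4-(triisopropylsilyloxy)benzoate | COC(=O)c1c(OC(C)=O)c(CC=C(C)C)c(O[Si](C(C)C)(C(C)C)C(C)C)c(CC=C(C)C)c1CCc1ccc(O[Si](C)(C)C(C)(C)C)cc1 | intermediate
17 | methyl 6-{2-[4-(tert-butyldimethylsilyloxy)phenyl]ethyl}-2-hydroxy-3,5-bis(3-methylbut-2-enyl)-4-(triisopropylsilyloxy)benzoate | COC(=O)c1c(O)c(CC=C(C)C)c(O[Si](C(C)C)(C(C)C)C(C)C)c(CC=C(C)C)c1CCc1ccc(O[Si](C)(C)C(C)(C)C)cc1 | intermediate
18 | methyl 2,4-dihydroxy-6-[2-(4-hydroxyphenyl)ethyl]-3,5-bis(3-methylbut-2-enyl)benzoate | COC(=O)c1c(O)c(CC=C(C)C)c(O)c(CC=C(C)C)c1CCc1ccc(O)cc1 | target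

**Totals**
Total step count: 11.
Longest linear sequence: 8 steps (1, 2, 4, 5, 6, 9, 10, 11), starting from 1.

**Steps most likely to fail**

Risk 1, step 9. The leading bond must join pyrone C6 and an alkyne carbon that each carry a CH2R group, on a diene that also holds two alkyl donors. Cycloaddition may therefore be outrun by silver-induced hydration or oligomerisation of the ynol ether, by [2+2] closure at C5, or by acetyl transfer from the C4 oxygen.

The fallback sets out from 9 and comes back at 18. The internal alkyne is given up for an unsubstituted and far more nucleophilic two-carbon partner, and the C5 prenyl group is delivered afterwards from the C4 oxygen.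
- Trimethylsilyl acetate is converted (LiN(i-Pr)2, Me3SiCl, THF, −78 °C) into 1,1-bis(trimethylsilyloxy)ethene F1.
- Heating 9 with F1 in toluene at 110 °C is the classical 2-pyrone/ketene acetal benzannulation: the CH2 terminus adds to C6, closure occurs at C3, and CO2 and then Me3SiOH are lost. It should give methyl 2-acetoxy-6-{2-[4-(tert-butyldimethylsilyloxy)phenyl]ethyl}-3-(3-methylbut-2-enyl)-4-(trimethylsilyloxy)benzoate F2.
- Dilute citric acid in aqueous THF turns F2 into methyl 2-acetoxy-6-{2-[4-(tert-butyldimethylsilyloxy)phenyl]ethyl}-4-hydroxy-3-(3-methylbut-2-enyl)benzoate F3.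
- O-alkylation with tert-butyl 2-methylbut-3-en-2-yl carbonate under zerovalent palladium catalysis (Pd(PPh3)4, THF, 0 °C) should give methyl 2-acetoxy-6-{2-[4-(tert-butyldimethylsilyloxy)phenyl]ethyl}-4-(2-methylbut-3-en-2-yloxy)-3-(3-methylbut-2-enyl)benzoate F4.
- Aromatic Claisen rearrangement (toluene, 130 °C, sealed tube) moves the allyl unit with inversion to the only free ortho position, C5. It should give methyl 2-acetoxy-6-{2-[4-(tert-butyldimethylsilyloxy)phenyl]ethyl}-4-hydroxy-3,5-bis(3-methylbut-2-enyl)benzoate F5.
- Methanolysis under the conditions of step 10 gives methyl 6-{2-[4-(tert-butyldimethylsilyloxy)phenyl]ethyl}-2,4-dihydroxy-3,5-bis(3-methylbut-2-enyl)benzoate F6, and Bu4NF/AcOH as in step 11 gives 18.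

Risk 2, step 8. The C2 methylene of 11 is both allylic and α to the ester. Proton transfer to LiCHBr2 or to the amide bases may compete with carbonyl addition, returning the ester or moving the alkene into conjugation. Part of the ynolate may also be silylated on carbon.

The fallback sets out from 5 and comes back at 13, and so at 14. The ynolate is made by oxidation of an acetylide instead of by rearrangement.
- Copper-catalysed coupling of 5 with HC≡CMgBr (CuCl 5 mol %, THF, 0 °C → rt) should give 5-methylhex-4-en-1-yne F7.
- n-BuLi (THF, −78 °C) gives lithium 5-methylhex-4-en-1-ynide F8.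
- Lithium tert-butyl peroxide (from t-BuOOH and LiN(SiMe3)2, −78 → 0 °C) transfers oxygen to the acetylide carbon to give 13.
- 13 is silylated with i-Pr3SiOTf as in step 8.

Risk 3, step 5. The stabilised tricarbonyl enolate may attack the hindered α-prenylated ester only slowly. Retro-Claisen loss of the acyl group under the action of released methanol, or Claisen-type carbocyclisation through the side-chain α-CH2, could then take over.

The fallback sets out from 3 and 4 and comes back at 8. The pyrone is closed before the prenyl group is present.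
- Acylation of 4 with 3 under the conditions of step 4 should give dimethyl 2-{3-[4-(tert-butyldimethylsilyloxy)phenyl]propanoyl}-3-oxopentanedioate F9.
- The unhindered CH2CO2Me arm of F9 lactonises (DBU, toluene, 60 °C) to methyl 6-{2-[4-(tert-butyldimethylsilyloxy)phenyl]ethyl}-4-hydroxy-2-oxo-2H-pyran-5-carboxylate F10.
- Tsuji–Trost allylation with 3-methylbut-2-enyl methyl carbonate (Pd(PPh3)4 5 mol %, THF, 50 °C) then places the prenyl group on C3. O-allylation is reversible under zerovalent palladium catalysis, and the soft pyronate carbon attacks the less substituted allyl terminus, so 8 should accumulate.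

**Further compounds**
F1 | step 9 | 1,1-bis(trimethylsilyloxy)ethene | C=C(O[Si](C)(C)C)O[Si](C)(C)C
F2 | step 9 | methyl 2-acetoxy-6-{2-[4-(tert-butyldimethylsilyloxy)phenyl]ethyl}-3-(3-methylbut-2-enyl)-4-(trimethylsilyloxy)benzoate | COC(=O)c1c(OC(C)=O)c(CC=C(C)C)c(O[Si](C)(C)C)cc1CCc1ccc(O[Si](C)(C)C(C)(C)C)cc1
F3 | step 9 | methyl 2-acetoxy-6-{2-[4-(tert-butyldimethylsilyloxy)phenyl]ethyl}-4-hydroxy-3-(3-methylbut-2-enyl)benzoate | COC(=O)c1c(OC(C)=O)c(CC=C(C)C)c(O)cc1CCc1ccc(O[Si](C)(C)C(C)(C)C)cc1
F4 | step 9 | methyl 2-acetoxy-6-{2-[4-(tert-butyldimethylsilyloxy)phenyl]ethyl}-4-(2-methylbut-3-en-2-yloxy)-3-(3-methylbut-2-enyl)benzoate | COC(=O)c1c(OC(C)=O)c(CC=C(C)C)c(OC(C)(C)C=C)cc1CCc1ccc(O[Si](C)(C)C(C)(C)C)cc1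
F5 | step 9 | methyl 2-acetoxy-6-{2-[4-(tert-butyldimethylsilyloxy)phenyl]ethyl}-4-hydroxy-3,5-bis(3-methylbut-2-enyl)benzoate | COC(=O)c1c(OC(C)=O)c(CC=C(C)C)c(O)c(CC=C(C)C)c1CCc1ccc(O[Si](C)(C)C(C)(C)C)cc1
F6 | step 9 | methyl 6-{2-[4-(tert-butyldimethylsilyloxy)phenyl]ethyl}-2,4-dihydroxy-3,5-bis(3-methylbut-2-enyl)benzoate | COC(=O)c1c(O)c(CC=C(C)C)c(O)c(CC=C(C)C)c1CCc1ccc(O[Si](C)(C)C(C)(C)C)cc1
F7 | step 8 | 5-methylhex-4-en-1-yne | C#CCC=C(C)C
F8 | step 8 | lithium 5-methylhex-4-en-1-ynide | [Li]C#CCC=C(C)C
F9 | step 5 | dimethyl 2-{3-[4-(tert-butyldimethylsilyloxy)phenyl]propanoyl}-3-oxopentanedioate | COC(=O)CC(=O)C(C(=O)OC)C(=O)CCc1ccc(O[Si](C)(C)C(C)(C)C)cc1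
F10 | step 5 | methyl 6-{2-[4-(tert-butyldimethylsilyloxy)phenyl]ethyl}-4-hydroxy-2-oxo-2H-pyran-5-carboxylate | O=C1OC(CCc2ccc(O[Si](C)(C)C(C)(C)C)cc2)=C(C(=O)OC)C(O)=C1
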